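## Structural features

Locants used throughout: indane C1–C7a (C1 carries the aryl group), benzodioxane O1′–C8a′ (O1′ on C8a′, C8′ bonded to C1).

1. The target joins an indane (benzene ring A fused to cyclopentane ring C) through C1 to C8′ of a 1,4-benzodioxane (benzene ring B fused to dioxane ring D).
2. Ring A is 1,2,3,4-tetrasubstituted: C3a and C7a belong to ring C, C7 carries the formyl group and C6 the phenol, which together form a salicylaldehyde.
3. C2 is a fully substituted alkene carbon carrying the exocyclic isopropylidene group; this unconjugated tetrasubstituted double bond can migrate into ring C (indene) or out to an isopropenyl group under acid.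
4. There are two stereocentres: C1 (R), a diarylmethine carbon that is also allylic, and C2′ (S) in ring D, which carries the 2-hydroxypropan-2-yl group. They are separated by C8′, C8a′ and O1′, so neither can control the other.
5. C1–H is doubly benzylic, allylic and peri to the formyl group; it is the fragile point towards acid, base, oxidants and any cation chemistry.
6. Ring B must be substituted at C8′, ortho to O1′, whereas electrophilic substitution of a preformed benzodioxane would go to C7′ (para to O4′, ortho to the methyl group).
7. The real difficulty is the combination of the C1 stereocentre, the adjacent tetrasubstituted exocyclic alkene and the crowded ring A.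
8. The key step exploits that C1 is bonded to two aryl carbons (C7a, C8′) and to the sp2 carbon C2. The C1–C2 bond of ring C can therefore be made as an sp3–sp2 cross-coupling between a diarylmethyl C–O electrophile (no β-hydrogen, configuration easy to set) and an alkenylboron at C2 that already contains the isopropylidene double bond.

## Logic of the disconnections

**21 from 19.** The C–O bonds of two protecting groups are cut (acetal at the C7 carbon, methoxymethyl on O6). The salicylaldehyde is unveiled last because it is electrophilic, acidic and peri to C1. The forward step must be mild enough not to move the C2 double bond.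

**19 from 18 (key).** The C1–C2 bond of ring C is cut. The product simplifies to an open diarylmethyl pivalate whose ring A carries a 2-boryl-3-methylbut-2-enyl chain. This turns the C1 problem into the configuration of a C–O bond, and the alkene problem into the constitution of an alkenylboronate. The demand is a ring closure that transfers the C–O configuration to C1 without a free cation or radical, and without acid.

**18 from 16 and 17.** The C3–C3a bond and the C2–B bond are cut. Three components (aryl bromide, allene, diboron) give the whole C3/C2/isopropylidene unit in one operation. The demand is regiocontrol: the aryl group must go to the CH2 terminus of 17 and boron to its central carbon, and the catalysts must spare the diarylmethyl ester.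

**16 from 15.** The O–acyl bond is cut. The demand is selective acylation of the secondary diarylcarbinol beside the tertiary alcohol of ring D.

**15 from 12 and 7.** The C1–C7a bond is cut. Two arenes of similar size are joined at an aldehyde carbon, which is convergent. The demand is catalyst control of the new carbinol centre, since C2′ is too far away to help, and a metal at C7a that tolerates the neighbouring bromide.

**12 from 11, 11 from 9, 9 from 8.** The acetal C–O bonds, the C7–CHO bond and the O–CH2 bond of the ether are cut. The four contiguous substituents of ring A come from one deprotonation at the only position flanked by oxygen and iodine. The demand is lithiation without halogen scrambling, and two halogens that can be addressed one after the other (iodine for C1, bromine for C3).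

**7 from 5 and 3.** The O4′–C3′ and O1′–C2′ bonds of ring D are cut. A catechol aldehyde and a C5 epoxy sulfonate remain. The demand is that the two phenoxides react in the right order (the oxygen remote from the formyl group first, at CH2), and that the second opens the epoxide at the secondary carbon with inversion.

**5 from 4, 3 from 1.** An O–CH3 bond and, for 3, the epoxide C–O bonds and the S–O bond are cut. The demand on the epoxidation is the absolute configuration that becomes (S) at C2′ after one inversion.

## Other disconnections considered

**Alternative 1:** the first idea, cutting C1–C8′. The 8′-lithiated benzodioxane A1 would be added to the 2-(propan-2-ylidene)indan-1-one A2, and the tertiary carbinol A3 reduced by ionic hydrogenation to 19.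
- The carbonyl of A2 is flanked by the peri C7 substituent and an isopropylidene methyl group, so addition of a hindered aryllithium is expected to be slow.
- The reduction passes through a planar diaryl allyl cation. Only C2′, five bonds away, is chiral, so no facial bias at C1 is expected.
- Hydride can also enter at the CMe2 terminus (indene), and the acid can migrate the double bond.
- The chosen plan never forms a cation at C1 and takes the configuration from a C–O bond set by a catalyst.

**Alternative 2:** the biomimetic cut, C1–C2 by cation–olefin cyclisation. The ortho-prenyl diarylcarbinol A4 would be ionised by acid; the prenyl double bond attacks C1 and the tertiary cation loses a proton.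
- It closes the same bond as the chosen plan and the precursor is simple.
- The diarylmethyl cation is planar, so C1 is uncontrolled.
- Proton loss can give the isopropenyl isomer A5 as well as the isopropylidene compound, or the cation can be trapped.
- The acid needed is incompatible with the acetal and the acetal-type ether.
- The chosen plan keeps the bond but replaces ionisation by invertive metal insertion and fixes the alkene position by ipso substitution at boron.

**Alternative 3:** construction of ring A, cutting C3a–C7a and C6–C7. The furan–ynal A6 would undergo an intramolecular Diels–Alder reaction, followed by opening of the oxygen bridge. The furan oxygen becomes the C6 hydroxyl, the ynal gives the C7 formyl group, and ring C closes at the same time, without protecting groups on ring A.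
- This is attractive for ring A, but the C1–H of A6 is propargylic to an ynal, benzylic and allylic. Isomerisation to an allenal, and with it loss of the C1 configuration, is expected to be easy.
- No reliable enantioselective access to a methine carrying aryl, alkynyl and tetrasubstituted alkenyl groups can be named.
- The plan therefore moves the stereochemical problem to a more labile intermediate. The chosen plan builds ring A in two steps by ortho-metalation and keeps C1 as a robust ester until the ring closure.

Key step: step 10

Assumption: 4 and 8 are taken to be catalogue compounds.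
Assumption: in step 7 the (S)-configured ligand is taken to deliver the aryl group to the Si face of the aldehyde, as this catalyst type does with simple aromatic aldehydes; if the hindered partners reverse the sense, the (R)-ligand is used.

## Route

Step 1
Reactants: 1 3-methylbut-2-en-1-ol
Product: 3 [(2R)-3,3-dimethyloxiran-2-yl]methyl 3-nitrobenzenesulfonate, via epoxy alcohol 2 (not isolated)
Conditions: Ti(OiPr)4 (5 mol%), D-(−)-diisopropyl tartrate (7 mol%), t-BuOOH, 4 Å MS, CH2Cl2, −20 °C; then P(OMe)3; then Et3N, DMAP (cat.), 3-nitrobenzenesulfonyl chloride, −10 °C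
Reagents that add atoms: tert-butyl hydroperoxide, CC(C)(C)OO; 3-nitrobenzenesulfonyl chloride, O=S(=O)(Cl)c1cccc([N+](=O)[O-])c1
Why: Katsuki–Sharpless asymmetric epoxidation: the D-(−)-tartrate ligand on titanium delivers oxygen to the face of the allylic alcohol that gives the (2R)-epoxy alcohol (the L-(+)-tartrate gives the (2S) series); the small, water-soluble epoxy alcohol is sulfonylated in the same flask, and the crystalline sulfonate should allow enrichment by recrystallisation.

Step 2
Reactants: 4 2-hydroxy-3-methoxy-5-methylbenzaldehyde
Product: 5 2,3-dihydroxy-5-methylbenzaldehyde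
Conditions: BBr3, CH2Cl2, −78 °C to 0 °C; H2O
Reagents that add atoms: none
Why: Lewis-acid O-demethylation of an aryl methyl ether (bromide attacks the methyl group of the boron-bound ether); the formyl group tolerates BBr3 at low temperature.

Step 3
Reactants: 5 2,3-dihydroxy-5-methylbenzaldehyde; 3 [(2R)-3,3-dimethyloxiran-2-yl]methyl 3-nitrobenzenesulfonate
Product: 7 (2S)-2-(2-hydroxypropan-2-yl)-6-methyl-2,3-dihydro-1,4-benzodioxine-8-carbaldehyde, via sodium epoxy ether phenolate 6 (not isolated)
Conditions: NaH (2.1 equiv), DMSO, rt; then 3, rt to 60 °C; H2O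
Reagents that add atoms: none
Why: Double O-alkylation in one flask: in the dianion the C3 phenoxide, which is neither conjugated with nor chelated to the formyl group, is the more nucleophilic and displaces the sulfonate at CH2 (SN2, epoxide untouched) to give 6; the remaining C2 phenoxide then opens the epoxide 6-exo-tet at the secondary carbon with inversion, which closes ring D, puts O1′ on the stereocentre and gives (S) at C2′ together with the tertiary alcohol.

Step 4
Reactants: 8 4-bromo-3-iodophenol
Product: 9 1-bromo-2-iodo-4-(methoxymethoxy)benzene
Conditions: MeOCH2Cl, i-Pr2NEt, CH2Cl2, 0 °C to rt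
Reagents that add atoms: chloromethyl methyl ether, COCCl
Why: Williamson-type O-alkylation; the methoxymethyl ether masks the phenol, serves as the directing group in step 5 and is inert to the bases and low-valent metals used later.

Step 5
Reactants: 9 1-bromo-2-iodo-4-(methoxymethoxy)benzene
Product: 11 3-bromo-2-iodo-6-(methoxymethoxy)benzaldehyde, via aryllithium 10 (not isolated)
Conditions: LiN(iPr)2, THF, −78 °C; DMF; then H2O
Reagents that add atoms: N,N-dimethylformamide, CN(C)C=O
Why: Directed ortho-lithiation: the proton between the methoxymethoxy group (which binds the lithium amide) and iodine is the most acidic of the ring and should be removed at −78 °C without halogen–metal exchange; formylation of the aryllithium completes the contiguous 1,2,3,4-pattern of ring A in one operation.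

Step 6
Reactants: 11 3-bromo-2-iodo-6-(methoxymethoxy)benzaldehyde
Product: 12 1-bromo-3-(dimethoxymethyl)-2-iodo-4-(methoxymethoxy)benzene
Conditions: HC(OMe)3, MeOH, pyridinium p-toluenesulfonate (5 mol%), rt
Reagents that add atoms: trimethyl orthoformate, COC(OC)OC; methanol, CO
Why: Acid-catalysed acetalisation; the dimethyl acetal protects the future C7 formyl group against the organomagnesium, alkoxide and boryl nucleophiles of steps 7 to 10, and the mild catalyst should leave the methoxymethyl ether intact.

Step 7
Reactants: 12 1-bromo-3-(dimethoxymethyl)-2-iodo-4-(methoxymethoxy)benzene; 7 (2S)-2-(2-hydroxypropan-2-yl)-6-methyl-2,3-dihydro-1,4-benzodioxine-8-carbaldehyde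
Product: 15 (R)-[6-bromo-2-(dimethoxymethyl)-3-(methoxymethoxy)phenyl][(2S)-2-(2-hydroxypropan-2-yl)-6-methyl-2,3-dihydro-1,4-benzodioxin-8-yl]methanol, via arylmagnesium chloride 13 (not isolated), via aryltitanium triisopropoxide 14 (not isolated)
Conditions: i-PrMgCl·LiCl, THF, −40 °C; Ti(OiPr)4 (excess), CH2Cl2, −78 °C; then 7, (S)-3-(3,5-diphenylphenyl)-H8-BINOL (5 mol%), 0 °C; H2O
Reagents that add atoms: none
Why: Iodine–magnesium exchange takes place at the carbon–iodine bond only (the bromide stays) and transmetalation gives an aryltitanium triisopropoxide; its addition to the aldehyde is a catalytic asymmetric aryl transfer under a chiral titanium bis-naphtholate, which should deliver the aryl group to the Si face of 7 and set the C1–O centre as (R) under catalyst control, the distant C2′ centre being a spectator; excess Ti(OiPr)4 also masks the tertiary alcohol as a titanate.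

Step 8
Reactants: 15 (R)-[6-bromo-2-(dimethoxymethyl)-3-(methoxymethoxy)phenyl][(2S)-2-(2-hydroxypropan-2-yl)-6-methyl-2,3-dihydro-1,4-benzodioxin-8-yl]methanol
Product: 16 (R)-[6-bromo-2-(dimethoxymethyl)-3-(methoxymethoxy)phenyl][(2S)-2-(2-hydroxypropan-2-yl)-6-methyl-2,3-dihydro-1,4-benzodioxin-8-yl]methyl 2,2-dimethylpropanoate
Conditions: NaH (1.1 equiv), THF, 0 °C; t-BuCOCl, 0 °C to rt
Reagents that add atoms: pivaloyl chloride, CC(C)(C)C(=O)Cl
Why: O-Acylation: one equivalent of NaH deprotonates the more acidic diarylcarbinol, and the hindered tertiary alcohol of ring D should not compete for pivaloyl chloride; the pivalate is chosen because its carbonyl resists alkoxide and low-valent metals, which leaves the benzylic C–O bond as the reactive site in step 10.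

Step 9
Reactants: 16 (R)-[6-bromo-2-(dimethoxymethyl)-3-(methoxymethoxy)phenyl][(2S)-2-(2-hydroxypropan-2-yl)-6-methyl-2,3-dihydro-1,4-benzodioxin-8-yl]methyl 2,2-dimethylpropanoate; 17 3-methylbuta-1,2-diene
Product: 18 (S)-{2-(dimethoxymethyl)-3-(methoxymethoxy)-6-[3-methyl-2-(4,4,5,5-tetramethyl-1,3,2-dioxaborolan-2-yl)but-2-en-1-yl]phenyl}[(2S)-2-(2-hydroxypropan-2-yl)-6-methyl-2,3-dihydro-1,4-benzodioxin-8-yl]methyl 2,2-dimethylpropanoate
Conditions: 17 (3 equiv), B2pin2, CuCl (10 mol%), PCy3 (12 mol%), Pd(OAc)2 (5 mol%), XPhos (10 mol%), NaOtBu, toluene, 50 °C, sealed tube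
Reagents that add atoms: bis(pinacolato)diboron, CC1(C)OB(OC1(C)C)B1OC(C)(C)C(C)(C)O1
Why: Cooperative copper/palladium arylboration of an allene (three-component carboboration): the borylcopper species adds across the unsubstituted C=C of 17 with boron on the central carbon and copper on CH2, and this allylcopper hands its CH2 terminus to the arylpalladium bromide formed at C3a–Br, so that reductive elimination gives the C3–C3a bond. The two methyl groups on the distal carbon are identical, so no alkene geometry has to be controlled; the stereodescriptor at the carbinol carbon changes from R to S only because bromine is replaced by carbon.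

Step 10
Reactants: 18 (S)-{2-(dimethoxymethyl)-3-(methoxymethoxy)-6-[3-methyl-2-(4,4,5,5-tetramethyl-1,3,2-dioxaborolan-2-yl)but-2-en-1-yl]phenyl}[(2S)-2-(2-hydroxypropan-2-yl)-6-methyl-2,3-dihydro-1,4-benzodioxin-8-yl]methyl 2,2-dimethylpropanoate
Product: 19 2-{(2S)-8-[(1R)-7-(dimethoxymethyl)-6-(methoxymethoxy)-2-(propan-2-ylidene)-2,3-dihydro-1H-inden-1-yl]-6-methyl-2,3-dihydro-1,4-benzodioxin-2-yl}propan-2-ol
Conditions: Ni(cod)2 (10 mol%), SIMes (12 mol%), NaOMe (2 equiv), n-BuOH (2 equiv), toluene, 60 °C
Reagents that add atoms: none
Why: Zerovalent nickel carrying the N-heterocyclic carbene inserts into the benzylic C1–O bond of the pivalate by backside (SN2-type) attack, which inverts C1 and gives a diarylmethylnickel species that has no β-hydrogen (both β-carbons are aromatic) and so cannot collapse by β-hydride elimination. Methoxide turns the pendant pinacol boronate into a borate that hands its alkenyl carbon C2 to nickel with retention, and reductive elimination, also with retention at C1, forms the C1–C2 bond. The closest known reaction type is the stereospecific nickel-catalysed Suzuki–Miyaura coupling of enantioenriched secondary benzylic and diarylmethyl pivalates or carbamates with boronic esters, which runs with inversion under carbene ligation; here it is used intramolecularly. Ring C is closed in a 5-exo sense at C1 (the leaving oxygen lies outside the new ring) through a six-membered nickelacycle Ni–C1–C7a–C3a–C3–C2. The only new stereocentre, C1, is controlled by the configuration of the C1–O bond of 18 (net inversion, giving 1R); C2′ is a spectator. The step needs insertion into the benzylic C–O bond and not into the aryl C–O bonds of the ether and of ring D, which the much easier activation of a diarylmethyl ester at 60 °C should secure. It also needs the double bond to stay in place, which is secured because the carbon that carried boron becomes C2 (ipso substitution) and the medium is basic. Intramolecular delivery should offset the slow transmetalation of a tetrasubstituted alkenylboronate.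

Step 11
Reactants: 19 2-{(2S)-8-[(1R)-7-(dimethoxymethyl)-6-(methoxymethoxy)-2-(propan-2-ylidene)-2,3-dihydro-1H-inden-1-yl]-6-methyl-2,3-dihydro-1,4-benzodioxin-2-yl}propan-2-ol
Product: 21 Diaporindene G, via methoxymethyl ether aldehyde 20 (not isolated)
Conditions: 2 M aq. HCl, THF, rt
Reagents that add atoms: water, O
Why: Aqueous acid hydrolyses the dimethyl acetal first and then the methoxymethyl ether, whose cleavage is eased by the neighbouring formyl group; dilute acid at room temperature should neither protonate the tetrasubstituted double bond nor ionise the tertiary alcohol, and C1 is not touched.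

## Compound list

1 | 3-methylbut-2-en-1-ol | CC(C)=CCO | starting material
2 | [(2R)-3,3-dimethyloxiran-2-yl]methanol | CC1(C)O[C@@H]1CO | intermediate
3 | [(2R)-3,3-dimethyloxiran-2-yl]methyl 3-nitrobenzenesulfonate | CC1(C)O[C@@H]1COS(=O)(=O)c1cccc([N+](=O)[O-])c1 | intermediate
4 | 2-hydroxy-3-methoxy-5-methylbenzaldehyde | COc1cc(C)cc(C=O)c1O | starting material
5 | 2,3-dihydroxy-5-methylbenzaldehyde | Cc1cc(O)c(O)c(C=O)c1 | intermediate
6 | sodium 2-{[(2R)-3,3-dimethyloxiran-2-yl]methoxy}-6-formyl-4-methylphenolate | Cc1cc(C=O)c([O-])c(OC[C@H]2OC2(C)C)c1.[Na+] | intermediate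
7 | (2S)-2-(2-hydroxypropan-2-yl)-6-methyl-2,3-dihydro-1,4-benzodioxine-8-carbaldehyde | O=Cc1cc(C)cc2c1O[C@H](C(C)(C)O)CO2 | intermediate
8 | 4-bromo-3-iodophenol | Oc1ccc(Br)c(I)c1 | starting material
9 | 1-bromo-2-iodo-4-(methoxymethoxy)benzene | COCOc1ccc(Br)c(I)c1 | intermediate
10 | [3-bromo-2-iodo-6-(methoxymethoxy)phenyl]lithium | COCOc1ccc(Br)c(I)c1[Li] | intermediate
11 | 3-bromo-2-iodo-6-(methoxymethoxy)benzaldehyde | COCOc1ccc(Br)c(I)c1C=O | intermediate
12 | 1-bromo-3-(dimethoxymethyl)-2-iodo-4-(methoxymethoxy)benzene | COCOc1ccc(Br)c(I)c1C(OC)OC | intermediate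
13 | [6-bromo-2-(dimethoxymethyl)-3-(methoxymethoxy)phenyl]magnesium chloride | COCOc1ccc(Br)c([Mg]Cl)c1C(OC)OC | intermediate
14 | [6-bromo-2-(dimethoxymethyl)-3-(methoxymethoxy)phenyl]titanium triisopropoxide | COCOc1ccc(Br)c([Ti](OC(C)C)(OC(C)C)OC(C)C)c1C(OC)OC | intermediate
15 | (R)-[6-bromo-2-(dimethoxymethyl)-3-(methoxymethoxy)phenyl][(2S)-2-(2-hydroxypropan-2-yl)-6-methyl-2,3-dihydro-1,4-benzodioxin-8-yl]methanol | COCOc1ccc(Br)c([C@H](O)c2cc(C)cc3c2O[C@H](C(C)(C)O)CO3)c1C(OC)OC | intermediate
16 | (R)-[6-bromo-2-(dimethoxymethyl)-3-(methoxymethoxy)phenyl][(2S)-2-(2-hydroxypropan-2-yl)-6-methyl-2,3-dihydro-1,4-benzodioxin-8-yl]methyl 2,2-dimethylpropanoate | COCOc1ccc(Br)c([C@H](OC(=O)C(C)(C)C)c2cc(C)cc3c2O[C@H](C(C)(C)O)CO3)c1C(OC)OC | intermediate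
17 | 3-methylbuta-1,2-diene | CC(C)=C=C | starting material
18 | (S)-{2-(dimethoxymethyl)-3-(methoxymethoxy)-6-[3-methyl-2-(4,4,5,5-tetramethyl-1,3,2-dioxaborolan-2-yl)but-2-en-1-yl]phenyl}[(2S)-2-(2-hydroxypropan-2-yl)-6-methyl-2,3-dihydro-1,4-benzodioxin-8-yl]methyl 2,2-dimethylpropanoate | COCOc1ccc(CC(B2OC(C)(C)C(C)(C)O2)=C(C)C)c([C@H](OC(=O)C(C)(C)C)c2cc(C)cc3c2O[C@H](C(C)(C)O)CO3)c1C(OC)OC | intermediate
19 | 2-{(2S)-8-[(1R)-7-(dimethoxymethyl)-6-(methoxymethoxy)-2-(propan-2-ylidene)-2,3-dihydro-1H-inden-1-yl]-6-methyl-2,3-dihydro-1,4-benzodioxin-2-yl}propan-2-ol | CC(C)=C1Cc2ccc(OCOC)c(C(OC)OC)c2[C@@H]1c1cc(C)cc2c1O[C@H](C(C)(C)O)CO2 | intermediate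
20 | (1R)-1-[(2S)-2-(2-hydroxypropan-2-yl)-6-methyl-2,3-dihydro-1,4-benzodioxin-8-yl]-6-(methoxymethoxy)-2-(propan-2-ylidene)-2,3-dihydro-1H-indene-7-carbaldehyde | CC(C)=C1Cc2ccc(OCOC)c(C=O)c2[C@@H]1c1cc(C)cc2c1O[C@H](C(C)(C)O)CO2 | intermediate
21 | Diaporindene G, (1R)-6-hydroxy-1-[(2S)-2-(2-hydroxypropan-2-yl)-6-methyl-2,3-dihydro-1,4-benzodioxin-8-yl]-2-(propan-2-ylidene)-2,3-dihydro-1H-indene-7-carbaldehyde | CC(C)=C1Cc2ccc(O)c(C=O)c2[C@@H]1c1cc(C)cc2c1O[C@H](C(C)(C)O)CO2 | target

## Step count and risks

Total: 11 steps. Longest linear sequence: 8 steps (steps 4 to 11, from 8). Least certain: step 10 (key), then steps 7, 9 and 11.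

**Step 10 (key).** The likely failure is slow transfer of the hindered tetrasubstituted alkenyl group from boron to the crowded diarylmethylnickel species. That intermediate then lives long enough for nickel–carbon homolysis, which erodes the stereochemical fidelity at C1, or for reduction and dimerisation; insertion itself may also be slow because ring A is substituted on both sides of C7a. The fallback gives up the metal and the chirality transfer and closes the same bond by an SN1 ipso-cyclisation. It sets out from 18: ionisation of the pivalate in 1,1,1,3,3,3-hexafluoropropan-2-ol, buffered with 2,6-di-tert-butylpyridine, lets the alkenylboronate attack the diarylmethyl cation at C2, and loss of boron restores the C2 double bond. It returns to the route at 19, which would be formed together with its C1 epimer, 2-{(2S)-8-[(1S)-7-(dimethoxymethyl)-6-(methoxymethoxy)-2-(propan-2-ylidene)-2,3-dihydro-1H-inden-1-yl]-6-methyl-2,3-dihydro-1,4-benzodioxin-2-yl}propan-2-ol F1. The two are diastereomers because of C2′ and would be separated by chromatography, at the cost of the material lost as F1.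

**Step 7.** The likely failure is poor facial discrimination together with low reactivity, because the aryl group to be transferred carries substituents on both ortho positions; elimination of the ortho-bromoaryl metal to an aryne on warming is a second risk. The fallback sets the carbinol centre by hydride delivery and not by aryl transfer. It sets out from 12 and 7: uncatalysed addition of 13 at −40 °C gives the carbinol as a mixture of both configurations, [6-bromo-2-(dimethoxymethyl)-3-(methoxymethoxy)phenyl][(2S)-2-(2-hydroxypropan-2-yl)-6-methyl-2,3-dihydro-1,4-benzodioxin-8-yl]methanol F2. Dess–Martin periodinane oxidises it to the diaryl ketone [6-bromo-2-(dimethoxymethyl)-3-(methoxymethoxy)phenyl][(2S)-2-(2-hydroxypropan-2-yl)-6-methyl-2,3-dihydro-1,4-benzodioxin-8-yl]methanone F3. Its two aryl groups differ strongly in twist, so asymmetric transfer hydrogenation (RuCl(p-cymene)[(S,S)-TsDPEN] or its mirror image, whichever delivers hydride to the required face, HCO2H/Et3N) should return the route to 15.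

**Step 9.** The likely failure is loss of regiocontrol when the allylcopper passes its carbon to palladium (coupling at the CMe2 terminus), or ionisation of the diarylmethyl pivalate by zerovalent palladium, or simple reduction of the C–Br bond. The fallback separates boron introduction from the C–C coupling. It sets out from 17: Pt(PPh3)4-catalysed diboration with B2pin2 at the unsubstituted double bond gives the bis(boronate) 2,2′-(3-methylbut-2-ene-1,2-diyl)bis(4,4,5,5-tetramethyl-1,3,2-dioxaborolane) F4. Its allylic C–B bond is then coupled chemoselectively with 16 in a Suzuki–Miyaura reaction (Pd(OAc)2, SPhos, K3PO4, THF/H2O), which returns to the route at 18.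

**Step 11.** The likely failure is acid-promoted migration of the exocyclic double bond into conjugation with ring A, or ionisation at the tertiary alcohol, during the slower ether cleavage. The fallback sets out from 19 and replaces the single Brønsted-acid operation by two stages: near-neutral acetal hydrolysis (pyridinium p-toluenesulfonate, acetone/H2O) with isolation of 20, then chelation-directed cleavage of the ether by MgBr2·OEt2 in Et2O, in which the ortho-formyl group binds magnesium. It returns to the route at 21 (no new compound: F0).

## Further compounds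

F1 | step 10 | 2-{(2S)-8-[(1S)-7-(dimethoxymethyl)-6-(methoxymethoxy)-2-(propan-2-ylidene)-2,3-dihydro-1H-inden-1-yl]-6-methyl-2,3-dihydro-1,4-benzodioxin-2-yl}propan-2-ol | CC(C)=C1Cc2ccc(OCOC)c(C(OC)OC)c2[C@H]1c1cc(C)cc2c1O[C@H](C(C)(C)O)CO2
F2 | step 7 | [6-bromo-2-(dimethoxymethyl)-3-(methoxymethoxy)phenyl][(2S)-2-(2-hydroxypropan-2-yl)-6-methyl-2,3-dihydro-1,4-benzodioxin-8-yl]methanol, both configurations at the carbinol carbon | COCOc1ccc(Br)c(C(O)c2cc(C)cc3c2O[C@H](C(C)(C)O)CO3)c1C(OC)OC
F3 | step 7 | [6-bromo-2-(dimethoxymethyl)-3-(methoxymethoxy)phenyl][(2S)-2-(2-hydroxypropan-2-yl)-6-methyl-2,3-dihydro-1,4-benzodioxin-8-yl]methanone | COCOc1ccc(Br)c(C(=O)c2cc(C)cc3c2O[C@H](C(C)(C)O)CO3)c1C(OC)OC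
F4 | step 9 | 2,2′-(3-methylbut-2-ene-1,2-diyl)bis(4,4,5,5-tetramethyl-1,3,2-dioxaborolane) | CC(C)=C(CB1OC(C)(C)C(C)(C)O1)B1OC(C)(C)C(C)(C)O1
F0 | step 11 | none | none
A1 | alternative 1 | lithium 2-[(2S)-8-lithio-6-methyl-2,3-dihydro-1,4-benzodioxin-2-yl]propan-2-olate | [Li]c1cc(C)cc2c1O[C@H](C(C)(C)O[Li])CO2
A2 | alternative 1 | 7-(dimethoxymethyl)-6-(methoxymethoxy)-2-(propan-2-ylidene)-2,3-dihydro-1H-inden-1-one | CC(C)=C1Cc2ccc(OCOC)c(C(OC)OC)c2C1=O
A3 | alternative 1 | 7-(dimethoxymethyl)-1-[(2S)-2-(2-hydroxypropan-2-yl)-6-methyl-2,3-dihydro-1,4-benzodioxin-8-yl]-6-(methoxymethoxy)-2-(propan-2-ylidene)-2,3-dihydro-1H-inden-1-ol, both configurations at C1 | CC(C)=C1Cc2ccc(OCOC)c(C(OC)OC)c2C1(O)c1cc(C)cc2c1O[C@H](C(C)(C)O)CO2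
A4 | alternative 2 | [2-(dimethoxymethyl)-3-(methoxymethoxy)-6-(3-methylbut-2-en-1-yl)phenyl][(2S)-2-(2-hydroxypropan-2-yl)-6-methyl-2,3-dihydro-1,4-benzodioxin-8-yl]methanol, both configurations at the carbinol carbon | CC(C)=CCc1ccc(OCOC)c(C(OC)OC)c1C(O)c1cc(C)cc2c1O[C@H](C(C)(C)O)CO2
A5 | alternative 2 | 2-{(2S)-8-[7-(dimethoxymethyl)-6-(methoxymethoxy)-2-(prop-1-en-2-yl)-2,3-dihydro-1H-inden-1-yl]-6-methyl-2,3-dihydro-1,4-benzodioxin-2-yl}propan-2-ol, stereoisomer mixture at C1 and C2 | C=C(C)C1Cc2ccc(OCOC)c(C(OC)OC)c2C1c1cc(C)cc2c1O[C@H](C(C)(C)O)CO2
A6 | alternative 3 | (4S)-5-(furan-2-ylmethyl)-4-[(2S)-2-(2-hydroxypropan-2-yl)-6-methyl-2,3-dihydro-1,4-benzodioxin-8-yl]-6-methylhept-5-en-2-ynal | O=CC#C[C@@H](C(Cc1ccco1)=C(C)C)c1cc(C)cc2c1O[C@H](C(C)(C)O)CO2
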